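**Strategy.** Ring A is disconnected across C4–C5 and C5–C6, so that C5 comes from carbon monoxide and the other five ring carbons from an open-chain 3-acyloxy-1,4-enyne. A rhodium-catalysed carbonylative [5+1] benzannulation closes ring A in one operation. It delivers the two oxygens around the lone C4–H already differentiated (C3 pivalate, C5 free hydroxyl), with the C2 benzyl, C1 phenethyl and C6 benzyl groups carried in from the chain. The precursor is a tertiary propargylic pivalate with a terminal alkyne, a benzyl group on the carbinol carbon and an E-trisubstituted alkene bearing the phenethyl and second benzyl groups; all three phenols are benzyl ethers.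

Key step: step 9

Assumption: the target name is read as the bibenzyl drawn by the SMILES (ring A: C1 ethylene bridge, C2 and C6 4-hydroxybenzyl, C3 OH, C4 H, C5 OMe; ring B: 3'-OH), and 2-[4-(benzyloxy)phenyl]ethanol is taken as a purchased material.

Step 1
Reactants: 1 2-(3-hydroxyphenyl)ethanol
Product: 2 2-[3-(benzyloxy)phenyl]ethanol
Conditions: BnBr, K2CO3, acetone, reflux
Reagents that add atoms: benzyl bromide, BrCc1ccccc1
Why: Williamson etherification in which K2CO3 ionises only the phenol, so the aryl oxygen is benzylated and the primary alcohol is kept for step 2.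

Step 2
Reactants: 2 2-[3-(benzyloxy)phenyl]ethanol
Product: 3 1-(benzyloxy)-3-(2-iodoethyl)benzene
Conditions: I2, PPh3, imidazole, CH2Cl2, 0 °C → rt
Reagents that add atoms: iodine, II
Why: Appel-type iodination converts the primary alcohol into the iodide by SN2 displacement of the oxyphosphonium group, and the benzyl ether is inert.

Step 3
Reactants: 3 1-(benzyloxy)-3-(2-iodoethyl)benzene; 4 triethyl phosphonoacetate
Product: 5 ethyl 4-[3-(benzyloxy)phenyl]-2-(diethoxyphosphoryl)butanoate (racemic)
Conditions: 4 (excess), NaH, DME, 0 °C; then 3, 70 °C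
Reagents that add atoms: none
Why: SN2 C-alkylation of the phosphonate-stabilised carbanion with a primary iodide, run with excess 4 to suppress dialkylation; the new stereocentre is racemic and disappears in step 5.

Step 4
Reactants: 6 2-[4-(benzyloxy)phenyl]ethanol
Product: 7 [4-(benzyloxy)phenyl]acetaldehyde
Conditions: Dess–Martin periodinane, CH2Cl2, 0 °C → rt; used at once
Reagents that add atoms: none
Why: Dess–Martin oxidation stops at the aldehyde under nearly neutral conditions, which suits an arylacetaldehyde that enolises and self-condenses easily and is therefore not stored.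

Step 5
Reactants: 5 ethyl 4-[3-(benzyloxy)phenyl]-2-(diethoxyphosphoryl)butanoate; 7 [4-(benzyloxy)phenyl]acetaldehyde
Product: 8 ethyl (E)-2-{2-[3-(benzyloxy)phenyl]ethyl}-4-[4-(benzyloxy)phenyl]but-2-enoate
Conditions: 5 (slight excess over base), NaH, THF, 0 °C; then 7, −78 → 0 °C; minor Z isomer removed by chromatography
Reagents that add atoms: none
Why: Horner–Wadsworth–Emmons olefination, in which reversible oxyanion formation and syn-elimination should favour the alkene with the ester trans to the new CH2Ar group (E), while the base deficit and low temperature limit enolisation of 7 and deconjugation of 8.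

Step 6
Reactants: 8 ethyl (E)-2-{2-[3-(benzyloxy)phenyl]ethyl}-4-[4-(benzyloxy)phenyl]but-2-enoate
Product: 9 (E)-2-{2-[3-(benzyloxy)phenyl]ethyl}-4-[4-(benzyloxy)phenyl]-N-methoxy-N-methylbut-2-enamide
Conditions: MeNHOMe·HCl, i-PrMgCl, THF, −20 → 0 °C
Reagents that add atoms: N,O-dimethylhydroxylamine hydrochloride, CNOC.Cl
Why: Weinreb amide formation by direct aminolysis of the ester with the chloromagnesium amide, which should acylate faster than it deprotonates at low temperature and leaves the alkene geometry untouched.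

Step 7
Reactants: 9 (E)-2-{2-[3-(benzyloxy)phenyl]ethyl}-4-[4-(benzyloxy)phenyl]-N-methoxy-N-methylbut-2-enamide; 10 4-(benzyloxy)benzyl chloride
Product: 12 (E)-1,5-bis[4-(benzyloxy)phenyl]-3-{2-[3-(benzyloxy)phenyl]ethyl}pent-3-en-2-one, via 4-(benzyloxy)benzylmagnesium chloride 11 (not isolated)
Conditions: 10, Mg, THF, 0 °C (slow addition); then 9, THF, −20 → 0 °C; aq. NH4Cl
Reagents that add atoms: none
Why: Weinreb ketone synthesis, in which the benzylic Grignard reagent adds once to give a chelated magnesium adduct that releases the ketone only on work-up, so over-addition and enolisation of the product are excluded in the flask.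

Step 8
Reactants: 12 (E)-1,5-bis[4-(benzyloxy)phenyl]-3-{2-[3-(benzyloxy)phenyl]ethyl}pent-3-en-2-one
Product: 14 (E)-3-[4-(benzyloxy)benzyl]-4-{2-[3-(benzyloxy)phenyl]ethyl}-6-[4-(benzyloxy)phenyl]hex-4-en-1-yn-3-yl pivalate (racemic), via bromomagnesium alkoxide 13 (not isolated)
Conditions: HC≡CMgBr, THF, 0 °C → rt; then PivCl, DMAP (cat.), 0 → 40 °C
Reagents that add atoms: ethynylmagnesium bromide, C#C[Mg]Br; pivaloyl chloride, CC(C)(C)C(=O)Cl
Why: 1,2-addition of an alkynyl Grignard reagent to the enone carbonyl, then O-acylation of the tertiary alkoxide by the acid chloride in the same flask, which avoids esterifying a hindered free tertiary alcohol; the carbinol stereocentre is formed racemic because step 9 erases it.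

Step 9
Reactants: 14 (E)-3-[4-(benzyloxy)benzyl]-4-{2-[3-(benzyloxy)phenyl]ethyl}-6-[4-(benzyloxy)phenyl]hex-4-en-1-yn-3-yl pivalate
Product: 16 2,4-bis[4-(benzyloxy)benzyl]-3-{2-[3-(benzyloxy)phenyl]ethyl}-5-hydroxyphenyl pivalate, via cyclohexadienone tautomer 15 (not isolated)
Conditions: [RhCl(CO)2]2 (5 mol %), CO (1 atm), ClCH2CH2Cl, 60 °C
Reagents that add atoms: carbon monoxide, [C-]#[O+]
Why: Monovalent rhodium activates the terminal alkyne of 14, the pivalate migrates from the carbinol carbon to the internal alkyne carbon through a five-membered dioxolenium ion, and the rhodium vinylcarbene formed at the former alkyne terminus is conjugated with the alkene; CO insertion at the carbene carbon (ring A bond C4–C5) gives a rhodium-bound dienylketene or acyl rhodacycle. Ring A is closed by 6π electrocyclisation (or C–C reductive elimination) between the CO carbon and the alkene CH (ring A bond C5–C6), and cyclohexadienone 15 tautomerises to the phenol. The closest known reaction is the [RhCl(CO)2]2-catalysed carbonylative [5+1] cycloaddition of 3-acyloxy-1,4-enynes to resorcinol monoesters, applied here to a more crowded tertiary ester. No stereocentre is formed, and the racemic carbinol centre of 14 is erased. The step needs 1,2- and not 1,3-acyloxy migration, which the unsubstituted alkyne terminus favours, and an unhindered ring closure at the alkene terminus, which the E geometry secures by turning hydrogen and not the benzyl group inward. The CO atmosphere should intercept the carbene before it closes to a cyclopentenone.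

Step 10
Reactants: 16 2,4-bis[4-(benzyloxy)benzyl]-3-{2-[3-(benzyloxy)phenyl]ethyl}-5-hydroxyphenyl pivalate
Product: 17 2,4-bis[4-(benzyloxy)benzyl]-3-{2-[3-(benzyloxy)phenyl]ethyl}-5-methoxyphenyl pivalate
Conditions: MeI, K2CO3, DMF (dry), rt
Reagents that add atoms: iodomethane, CI
Why: Williamson O-methylation of the only free phenol, with the aryl pivalate stable to K2CO3 in dry DMF; because C2 and C6 of ring A carry identical benzyl groups, the two oxygens are interchangeable and only mono-methylation has to be secured.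

Step 11
Reactants: 17 2,4-bis[4-(benzyloxy)benzyl]-3-{2-[3-(benzyloxy)phenyl]ethyl}-5-methoxyphenyl pivalate
Product: 18 2,4-bis[4-(benzyloxy)benzyl]-3-{2-[3-(benzyloxy)phenyl]ethyl}-5-methoxyphenol
Conditions: NaOMe, MeOH/THF, rt → 40 °C; aq. NH4Cl
Reagents that add atoms: none
Why: Zemplén-type transesterification, in which methoxide cleaves the aryl pivalate to the phenoxide and methyl pivalate while benzyl and methyl ethers are inert.

Step 12
Reactants: 18 2,4-bis[4-(benzyloxy)benzyl]-3-{2-[3-(benzyloxy)phenyl]ethyl}-5-methoxyphenol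
Product: 19 3,3'-dihydroxy-2,6-bis(4-hydroxybenzyl)-5-methoxybibenzyl
Conditions: H2 (1 atm), Pd on carbon, EtOAc/MeOH, rt
Reagents that add atoms: none
Why: Catalytic hydrogenolysis cleaves the three aryl benzyl ethers under neutral conditions, leaves the methyl ether and the diarylmethane and bibenzyl C–C bonds intact, and frees the oxidation-prone polyphenol only in the last, base-free step.

**Compound list**

1 | 2-(3-hydroxyphenyl)ethanol | OCCc1cccc(O)c1 | starting material
2 | 2-[3-(benzyloxy)phenyl]ethanol | OCCc1cccc(OCc2ccccc2)c1 | intermediate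
3 | 1-(benzyloxy)-3-(2-iodoethyl)benzene | ICCc1cccc(OCc2ccccc2)c1 | intermediate
4 | triethyl phosphonoacetate | CCOC(=O)CP(=O)(OCC)OCC | starting material
5 | ethyl 4-[3-(benzyloxy)phenyl]-2-(diethoxyphosphoryl)butanoate (racemic) | CCOC(=O)C(CCc1cccc(OCc2ccccc2)c1)P(=O)(OCC)OCC | intermediate
6 | 2-[4-(benzyloxy)phenyl]ethanol | OCCc1ccc(OCc2ccccc2)cc1 | starting material
7 | [4-(benzyloxy)phenyl]acetaldehyde | O=CCc1ccc(OCc2ccccc2)cc1 | intermediate
8 | ethyl (E)-2-{2-[3-(benzyloxy)phenyl]ethyl}-4-[4-(benzyloxy)phenyl]but-2-enoate | CCOC(=O)/C(CCc1cccc(OCc2ccccc2)c1)=C/Cc1ccc(OCc2ccccc2)cc1 | intermediate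
9 | (E)-2-{2-[3-(benzyloxy)phenyl]ethyl}-4-[4-(benzyloxy)phenyl]-N-methoxy-N-methylbut-2-enamide | CON(C)C(=O)/C(CCc1cccc(OCc2ccccc2)c1)=C/Cc1ccc(OCc2ccccc2)cc1 | intermediate
10 | 4-(benzyloxy)benzyl chloride | ClCc1ccc(OCc2ccccc2)cc1 | starting material
11 | 4-(benzyloxy)benzylmagnesium chloride (not isolated) | Cl[Mg]Cc1ccc(OCc2ccccc2)cc1 | intermediate
12 | (E)-1,5-bis[4-(benzyloxy)phenyl]-3-{2-[3-(benzyloxy)phenyl]ethyl}pent-3-en-2-one | O=C(Cc1ccc(OCc2ccccc2)cc1)/C(CCc1cccc(OCc2ccccc2)c1)=C/Cc1ccc(OCc2ccccc2)cc1 | intermediate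
13 | bromomagnesium (E)-3-[4-(benzyloxy)benzyl]-4-{2-[3-(benzyloxy)phenyl]ethyl}-6-[4-(benzyloxy)phenyl]hex-4-en-1-yn-3-olate (racemic, not isolated) | C#CC(O[Mg]Br)(Cc1ccc(OCc2ccccc2)cc1)/C(CCc1cccc(OCc2ccccc2)c1)=C/Cc1ccc(OCc2ccccc2)cc1 | intermediate
14 | (E)-3-[4-(benzyloxy)benzyl]-4-{2-[3-(benzyloxy)phenyl]ethyl}-6-[4-(benzyloxy)phenyl]hex-4-en-1-yn-3-yl pivalate (racemic) | C#CC(OC(=O)C(C)(C)C)(Cc1ccc(OCc2ccccc2)cc1)/C(CCc1cccc(OCc2ccccc2)c1)=C/Cc1ccc(OCc2ccccc2)cc1 | intermediate
15 | 4,6-bis[4-(benzyloxy)benzyl]-5-{2-[3-(benzyloxy)phenyl]ethyl}-3-oxocyclohexa-1,5-dien-1-yl pivalate (racemic, not isolated) | O=C1C=C(OC(=O)C(C)(C)C)C(Cc2ccc(OCc3ccccc3)cc2)=C(CCc2cccc(OCc3ccccc3)c2)C1Cc1ccc(OCc2ccccc2)cc1 | intermediate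
16 | 2,4-bis[4-(benzyloxy)benzyl]-3-{2-[3-(benzyloxy)phenyl]ethyl}-5-hydroxyphenyl pivalate | Oc1cc(OC(=O)C(C)(C)C)c(Cc2ccc(OCc3ccccc3)cc2)c(CCc2cccc(OCc3ccccc3)c2)c1Cc1ccc(OCc2ccccc2)cc1 | intermediate
17 | 2,4-bis[4-(benzyloxy)benzyl]-3-{2-[3-(benzyloxy)phenyl]ethyl}-5-methoxyphenyl pivalate | COc1cc(OC(=O)C(C)(C)C)c(Cc2ccc(OCc3ccccc3)cc2)c(CCc2cccc(OCc3ccccc3)c2)c1Cc1ccc(OCc2ccccc2)cc1 | intermediate
18 | 2,4-bis[4-(benzyloxy)benzyl]-3-{2-[3-(benzyloxy)phenyl]ethyl}-5-methoxyphenol | COc1cc(O)c(Cc2ccc(OCc3ccccc3)cc2)c(CCc2cccc(OCc3ccccc3)c2)c1Cc1ccc(OCc2ccccc2)cc1 | intermediate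
19 | 3,3'-dihydroxy-2,6-bis(4-hydroxybenzyl)-5-methoxybibenzyl | COc1cc(O)c(Cc2ccc(O)cc2)c(CCc2cccc(O)c2)c1Cc1ccc(O)cc1 | target

**Step count and risk**

Total step count: 12. Longest linear sequence: 11 steps (steps 1, 2, 3, 5, 6, 7, 8, 9, 10, 11, 12, from 1 to 19).

Steps most likely to fail:

Step 9. At the crowded tertiary ester the 1,3-acyloxy shift to an allenyl ester, or closure of the carbene to a five-membered ring before CO uptake, may outrun the [5+1] pathway, or turnover may stall at the fully substituted alkene carbon. The fallback abandons the benzannulation and decorates a preformed resorcinol ring. It sets out from iodide 3 (with chloride 10 as the benzyl source) and returns to the route at target 19.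
- Benzylation of purchased 3-bromo-5-methoxyphenol (BnBr, K2CO3, acetone) would give 1-(benzyloxy)-3-bromo-5-methoxybenzene F1.
- Zinc insertion into 3 (Zn dust, LiCl, THF) would give {2-[3-(benzyloxy)phenyl]ethyl}zinc iodide F2.
- Negishi coupling of F2 with F1 (Pd(OAc)2, SPhos, THF, 50 °C) would give the bibenzyl 1-(benzyloxy)-3-{2-[3-(benzyloxy)phenyl]ethyl}-5-methoxybenzene F3.
- Electrophilic bromination with NBS (2 equiv, MeCN, 0 °C) should occur on the doubly activated ring A para to each alkoxy group and give 1-(benzyloxy)-2,4-dibromo-3-{2-[3-(benzyloxy)phenyl]ethyl}-5-methoxybenzene F4.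
- Twofold Negishi coupling with 4-(benzyloxy)benzylzinc chloride F5 (from 10, Zn dust, LiCl, THF) under the same zerovalent palladium catalysis would give 1-(benzyloxy)-2,4-bis[4-(benzyloxy)benzyl]-3-{2-[3-(benzyloxy)phenyl]ethyl}-5-methoxybenzene F6.
- Hydrogenolysis of F6 under the conditions of step 12 would give 19.

Step 5. The basic phosphonate carbanion may enolise and self-condense the arylacetaldehyde, the new double bond may drift into conjugation with the 4-(benzyloxy)phenyl ring, and E selectivity may be incomplete. Both geometric isomers should still converge on 16, since the alkene geometry is lost on aromatisation, but the Z isomer would close more slowly. The fallback is a base-free Wittig reaction that sets out from iodide 3 and returns at enoate 8.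
- Heating 3 with Ph3P=CHCO2Et in EtOAc would give {4-[3-(benzyloxy)phenyl]-1-ethoxy-1-oxobutan-2-yl}triphenylphosphonium iodide F7.
- Aqueous NaOH/CH2Cl2 would convert F7 into the stabilised ylide ethyl 4-[3-(benzyloxy)phenyl]-2-(triphenylphosphoranylidene)butanoate F8.
- Reaction of F8 with aldehyde 7 (toluene, 60 °C) should give 8 with the E preference typical of α-substituted stabilised ylides.

Step 8. The acetylide may deprotonate the benzylic α-CH2 of the ketone instead of adding, and acylation of the congested magnesium alkoxide may be slow enough for C-acylation at the alkyne terminus to compete. The fallback is a stepwise sequence with a silyl-capped alkyne that sets out from enone 12 and returns at pivalate 14.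
- LiC≡CSiMe3 with anhydrous CeCl3 (THF, −78 °C) would give (E)-3-[4-(benzyloxy)benzyl]-4-{2-[3-(benzyloxy)phenyl]ethyl}-6-[4-(benzyloxy)phenyl]-1-(trimethylsilyl)hex-4-en-1-yn-3-ol F9.
- Deprotonation with LiN(SiMe3)2 and acylation with PivCl (THF, −78 °C → rt) would give (E)-3-[4-(benzyloxy)benzyl]-4-{2-[3-(benzyloxy)phenyl]ethyl}-6-[4-(benzyloxy)phenyl]-1-(trimethylsilyl)hex-4-en-1-yn-3-yl pivalate F10.
- K2CO3 in MeOH at rt would remove the silyl group from F10 and give 14.

**Further compounds**

F1 | step 9 | 1-(benzyloxy)-3-bromo-5-methoxybenzene | COc1cc(Br)cc(OCc2ccccc2)c1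
F2 | step 9 | {2-[3-(benzyloxy)phenyl]ethyl}zinc iodide | I[Zn]CCc1cccc(OCc2ccccc2)c1
F3 | step 9 | 1-(benzyloxy)-3-{2-[3-(benzyloxy)phenyl]ethyl}-5-methoxybenzene | COc1cc(CCc2cccc(OCc3ccccc3)c2)cc(OCc2ccccc2)c1
F4 | step 9 | 1-(benzyloxy)-2,4-dibromo-3-{2-[3-(benzyloxy)phenyl]ethyl}-5-methoxybenzene | COc1cc(OCc2ccccc2)c(Br)c(CCc2cccc(OCc3ccccc3)c2)c1Br
F5 | step 9 | 4-(benzyloxy)benzylzinc chloride | Cl[Zn]Cc1ccc(OCc2ccccc2)cc1
F6 | step 9 | 1-(benzyloxy)-2,4-bis[4-(benzyloxy)benzyl]-3-{2-[3-(benzyloxy)phenyl]ethyl}-5-methoxybenzene | COc1cc(OCc2ccccc2)c(Cc2ccc(OCc3ccccc3)cc2)c(CCc2cccc(OCc3ccccc3)c2)c1Cc1ccc(OCc2ccccc2)cc1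
F7 | step 5 | {4-[3-(benzyloxy)phenyl]-1-ethoxy-1-oxobutan-2-yl}triphenylphosphonium iodide | CCOC(=O)C(CCc1cccc(OCc2ccccc2)c1)[P+](c1ccccc1)(c1ccccc1)c1ccccc1.[I-]
F8 | step 5 | ethyl 4-[3-(benzyloxy)phenyl]-2-(triphenylphosphoranylidene)butanoate | CCOC(=O)C(CCc1cccc(OCc2ccccc2)c1)=P(c1ccccc1)(c1ccccc1)c1ccccc1
F9 | step 8 | (E)-3-[4-(benzyloxy)benzyl]-4-{2-[3-(benzyloxy)phenyl]ethyl}-6-[4-(benzyloxy)phenyl]-1-(trimethylsilyl)hex-4-en-1-yn-3-ol | C[Si](C)(C)C#CC(O)(Cc1ccc(OCc2ccccc2)cc1)/C(CCc1cccc(OCc2ccccc2)c1)=C/Cc1ccc(OCc2ccccc2)cc1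
F10 | step 8 | (E)-3-[4-(benzyloxy)benzyl]-4-{2-[3-(benzyloxy)phenyl]ethyl}-6-[4-(benzyloxy)phenyl]-1-(trimethylsilyl)hex-4-en-1-yn-3-yl pivalate | C[Si](C)(C)C#CC(OC(=O)C(C)(C)C)(Cc1ccc(OCc2ccccc2)cc1)/C(CCc1cccc(OCc2ccccc2)c1)=C/Cc1ccc(OCc2ccccc2)cc1
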